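A direct plan would build each ring on its own as a benzoate (Michael–Dieckmann ring synthesis, aromatisation with bromine) and would reach ring A from methyl 2,4-dihydroxy-6-methylbenzoate A1 by formylation at C3, double O-methylation, reduction, saponification and silylation, to give the acid A2.
It would then join A2, as its acid chloride, to the free 4-OH of the allyl ester A3 of ring B, and would unmask the protected depside A4 with fluoride and then with zerovalent palladium.
Weak step (a), the run-up to A1: ring synthesis, exhaustive bromination and hydrogenolysis of both bromines would be spent on a simple orsellinate, and about eight steps would stand in a line before ring A is ready.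
Weak step (b), the stretch around the coupling: hot hydroxide on a di-ortho-substituted benzoate, double silylation with partial desilylation, and an allyl ester put on and taken off would be some six operations that build no bond of the skeleton.
Weak step (c), the ester bond itself: a 2,6-disubstituted benzoyl chloride would have to acylate a flanked phenol beside a second free OH, late, with a silyl ether and an ionisable benzylic position in the molecule.

**Retrosynthetic overview**
Ring A (C1 with the depside carbonyl, C2–OMe, C3–CH2O, C4–OMe, C5–H, C6–CH3) is never made as a benzoic acid: it is cut at C1–C2 and C5–C6 and closed last, by a Diels–Alder benzannulation.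
The diene (C2 to C5) is a 1,1,3-trimethoxybutadiene that already holds both methoxy groups and the silyloxymethyl group; the dienophile (C1, C6, the methyl group and the finished C(=O)–O link) is the but-2-ynoate ester of the ring B phenol.
Ring B is bought as the acid; its O-4 ester is made on unhindered but-2-ynoic acid, and ring A then forms around this carbonyl and becomes aromatic by loss of methanol.
So no hindered acid is activated or saponified, ring A needs no bromination, formylation, methylation or reduction, and the two silicon-based protecting groups leave together in the last step.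

Key step: step 6

Remark: the Weinreb amide 4 and the acid 12 are taken as purchasable building blocks; the target is achiral, so no step has to control configuration.

**Step 1**
Reactants: 1 chlorodiphenylphosphine; 2 trimethyl orthoformate
Product: 3 (dimethoxymethyl)diphenylphosphine oxide
Conditions: neat, 0 °C → 60 °C; crystallisation (toluene/hexane)
Reagents that add atoms: none
Why: Michaelis–Arbuzov-type reaction, in which trivalent phosphorus attacks the dimethoxycarbenium ion from the orthoformate and chloride demethylates the methoxyphosphonium ion to the phosphine oxide.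

**Step 2**
Reactants: 4 2-{[tert-butyl(dimethyl)silyl]oxy}-N-methoxy-N-methylacetamide; 5 methoxyethene (methyl vinyl ether)
Product: 8 1-{[tert-butyl(dimethyl)silyl]oxy}-3-methoxybut-3-en-2-one, via 1-methoxyvinyllithium 6 (not isolated), via tetrahedral lithium alkoxide 7 (not isolated)
Conditions: 5 (3 equiv), tBuLi (1.5 equiv), THF, −78 → 0 °C; then 4, −78 → −30 °C; aq. NH4Cl
Reagents that add atoms: tert-butyllithium, [Li]C(C)(C)C (its lithium sits only in 6 and 7 and leaves as lithium chloride)
Why: Weinreb ketone synthesis with an α-alkoxyvinyl anion (α-lithiation of the vinyl ether), in which the chelated adduct 7 cannot collapse before the quench, so the reaction should stop at the ketone, and the neutral quench keeps the enol ether.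

**Step 3**
Reactants: 8 1-{[tert-butyl(dimethyl)silyl]oxy}-3-methoxybut-3-en-2-one; 3 (dimethoxymethyl)diphenylphosphine oxide
Product: 11 2-({[tert-butyl(dimethyl)silyl]oxy}methyl)-1,1,3-trimethoxybuta-1,3-diene, via lithiated phosphine oxide 9 (not isolated), via β-oxido phosphine oxide adduct 10 (not isolated)
Conditions: 3 (1.2 equiv), LiN(iPr)2 (1.2 equiv), THF, −100 °C; then 8, −100 → −78 °C; then KOtBu (1.3 equiv), −78 °C → rt; pentane, filtration, Kugelrohr distillation, used at once
Reagents that add atoms: lithium diisopropylamide, [Li]N(C(C)C)C(C)C (its lithium sits only in 9 and 10)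
Why: Horner–Wittig olefination to a ketene O,O-acetal, in which the lithiated phosphine oxide should add 1,2 to the ketone at −100 °C and the potassium alkoxide eliminates diphenylphosphinate; the new double bond carries two identical methoxy groups, so no alkene geometry arises.

**Step 4**
Reactants: 12 2,4-dihydroxy-3,6-dimethylbenzoic acid; 13 2-(trimethylsilyl)ethanol
Product: 15 2-(trimethylsilyl)ethyl 2,4-dihydroxy-3,6-dimethylbenzoate, via alkoxyphosphonium carboxylate 14 (not isolated)
Conditions: 13 (1.1 equiv), PPh3 (1.1 equiv), DIAD (1.1 equiv), THF, 0 °C → rt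
Reagents that add atoms: triphenylphosphine, c1ccc(cc1)P(c1ccccc1)c1ccccc1 (sits only in 14 and leaves as the oxide)
Why: Mitsunobu esterification, in which the carboxylate, far more acidic than either phenol, attacks the activated primary alcohol, so the di-ortho-substituted carboxyl group is esterified at oxygen and its hindered carbonyl carbon is never attacked.

**Step 5**
Reactants: 15 2-(trimethylsilyl)ethyl 2,4-dihydroxy-3,6-dimethylbenzoate; 16 but-2-ynoic acid
Product: 18 2-(trimethylsilyl)ethyl 4-(but-2-ynoyloxy)-2-hydroxy-3,6-dimethylbenzoate, via O-acylisourea 17 (not isolated)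
Conditions: 16 (1.1 equiv), DCC (1.1 equiv), DMAP (5 mol %), CH2Cl2, 0 °C
Reagents that add atoms: N,N'-dicyclohexylcarbodiimide, C(=NC1CCCCC1)=NC1CCCCC1 (sits only in 17 and leaves as the urea)
Why: Steglich esterification of an unhindered alkynoic acid, which should take the free 4-OH because the 2-OH is tied up in a hydrogen bond to the ester carbonyl and lies between two substituents.

**Step 6**
Reactants: 18 2-(trimethylsilyl)ethyl 4-(but-2-ynoyloxy)-2-hydroxy-3,6-dimethylbenzoate; 11 2-({[tert-butyl(dimethyl)silyl]oxy}methyl)-1,1,3-trimethoxybuta-1,3-diene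
Product: 22 2-(trimethylsilyl)ethyl 4-{[3-({[tert-butyl(dimethyl)silyl]oxy}methyl)-2,4-dimethoxy-6-methylbenzoyl]oxy}-2-hydroxy-3,6-dimethylbenzoate, via aryl trimethylsilyl ether 19 (not isolated), via cyclohexadiene cycloadduct 20 (not isolated), via silylated depside 21 (not isolated)
Conditions: BSA (1.2 equiv), toluene, 60 °C, 1 h; then 11 (2.5 equiv), 110 °C, sealed tube; then THF/5 % aq. citric acid, 0 °C
Reagents that add atoms: N,O-bis(trimethylsilyl)acetamide, CC(=N[Si](C)(C)C)O[Si](C)(C)C (its Me3Si group sits only in 19, 20 and 21 and leaves in the work-up)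
Why: Normal-electron-demand Diels–Alder reaction of the electron-rich 1,1,3-trioxygenated diene 11 with the aryl alk-2-ynoate, followed by 1,4-elimination of methanol from the bis-allylic ketal, which makes ring A aromatic (Diels–Alder/aromatisation benzannulation). The closest known reaction type is the cycloaddition of 1,1-dimethoxy-3-silyloxybuta-1,3-dienes with alk-2-ynoates, which gives 6-alkyl-2-methoxy-4-oxygenated benzoates; here the 3-oxygen is a methyl ether instead of a silyl ether. Ring A closes in the (4+2) mode with the new bonds C1–C2 and C5–C6: the terminal CH2 of the diene (largest HOMO coefficient, β to the 3-methoxy group) attacks the methyl-bearing β-carbon of the ynoate (largest LUMO coefficient) and the ketene acetal carbon joins the α-carbon, so the carbonyl that already carries ring B ends up between OMe and CH3. No stereocentre is formed; the step needs regioselectivity and chemoselectivity, which should come from this matched polarisation, from the ketal carbon carrying only methoxy groups (whichever leaves, C2 keeps OMe), and from masking the chelated phenol of ring B in the flask as a trimethylsilyl ether so that it cannot protonate the ketene acetal. The aryl ester makes the ynoate a better dienophile than an alkyl ester, and the silyl ether, the silylethyl ester and the depside link should be inert to neutral heat.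

**Step 7**
Reactants: 22 2-(trimethylsilyl)ethyl 4-{[3-({[tert-butyl(dimethyl)silyl]oxy}methyl)-2,4-dimethoxy-6-methylbenzoyl]oxy}-2-hydroxy-3,6-dimethylbenzoate
Product: 23 2-hydroxy-4-{[3-(hydroxymethyl)-2,4-dimethoxy-6-methylbenzoyl]oxy}-3,6-dimethylbenzoic acid (target)
Conditions: Bu4NF (4 equiv), THF, 0 °C → rt; cold aq. KHSO4 to pH 4
Reagents that add atoms: none
Why: Fluoride-induced desilylation of the primary silyl ether and fluoride-induced β-elimination (fragmentation) of the 2-(trimethylsilyl)ethyl ester in one operation; the di-ortho-substituted depside ester should resist, and the cold, mild acidification spares the electron-rich benzylic alcohol and avoids decarboxylation.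

## Compound list
1 | chlorodiphenylphosphine | ClP(c1ccccc1)c1ccccc1 | starting material
2 | trimethyl orthoformate | COC(OC)OC | starting material
3 | (dimethoxymethyl)diphenylphosphine oxide | COC(OC)P(=O)(c1ccccc1)c1ccccc1 | intermediate
4 | 2-{[tert-butyl(dimethyl)silyl]oxy}-N-methoxy-N-methylacetamide | CON(C)C(=O)CO[Si](C)(C)C(C)(C)C | starting material
5 | methoxyethene (methyl vinyl ether) | COC=C | starting material
6 | 1-methoxyvinyllithium (not isolated) | [Li]C(=C)OC | intermediate
7 | lithium alkoxide of the tetrahedral adduct of 6 to 4 (racemic, not isolated) | COC(=C)C(O[Li])(CO[Si](C)(C)C(C)(C)C)N(C)OC | intermediate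
8 | 1-{[tert-butyl(dimethyl)silyl]oxy}-3-methoxybut-3-en-2-one | C=C(OC)C(=O)CO[Si](C)(C)C(C)(C)C | intermediate
9 | [lithio(dimethoxy)methyl]diphenylphosphine oxide (not isolated) | COC(OC)([Li])P(=O)(c1ccccc1)c1ccccc1 | intermediate
10 | lithium alkoxide of the adduct of 9 to the ketone 8 (racemic, not isolated) | COC(=C)C(O[Li])(CO[Si](C)(C)C(C)(C)C)C(OC)(OC)P(=O)(c1ccccc1)c1ccccc1 | intermediate
11 | 2-({[tert-butyl(dimethyl)silyl]oxy}methyl)-1,1,3-trimethoxybuta-1,3-diene | C=C(OC)C(CO[Si](C)(C)C(C)(C)C)=C(OC)OC | intermediate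
12 | 2,4-dihydroxy-3,6-dimethylbenzoic acid | Cc1cc(O)c(C)c(O)c1C(=O)O | starting material
13 | 2-(trimethylsilyl)ethanol | C[Si](C)(C)CCO | starting material
14 | triphenyl[2-(trimethylsilyl)ethoxy]phosphonium 2,4-dihydroxy-3,6-dimethylbenzoate (not isolated) | C[Si](C)(C)CCO[P+](c1ccccc1)(c1ccccc1)c1ccccc1.Cc1cc(O)c(C)c(O)c1C(=O)[O-] | intermediate
15 | 2-(trimethylsilyl)ethyl 2,4-dihydroxy-3,6-dimethylbenzoate | Cc1cc(O)c(C)c(O)c1C(=O)OCC[Si](C)(C)C | intermediate
16 | but-2-ynoic acid | CC#CC(=O)O | starting material
17 | O-(but-2-ynoyl)-N,N'-dicyclohexylisourea (not isolated) | CC#CC(=O)OC(NC1CCCCC1)=NC1CCCCC1 | intermediate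
18 | 2-(trimethylsilyl)ethyl 4-(but-2-ynoyloxy)-2-hydroxy-3,6-dimethylbenzoate | CC#CC(=O)Oc1cc(C)c(C(=O)OCC[Si](C)(C)C)c(O)c1C | intermediate
19 | 2-(trimethylsilyl)ethyl 4-(but-2-ynoyloxy)-3,6-dimethyl-2-[(trimethylsilyl)oxy]benzoate (not isolated) | CC#CC(=O)Oc1cc(C)c(C(=O)OCC[Si](C)(C)C)c(O[Si](C)(C)C)c1C | intermediate
20 | cyclohexa-1,4-diene cycloadduct of 19 and 11, with the 6,6-dimethoxy ketal carbon next to the ester-bearing carbon (not isolated) | COC1(OC)C(C(=O)Oc2cc(C)c(C(=O)OCC[Si](C)(C)C)c(O[Si](C)(C)C)c2C)=C(C)CC(OC)=C1CO[Si](C)(C)C(C)(C)C | intermediate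
21 | 2-(trimethylsilyl)ethyl 4-{[3-({[tert-butyl(dimethyl)silyl]oxy}methyl)-2,4-dimethoxy-6-methylbenzoyl]oxy}-3,6-dimethyl-2-[(trimethylsilyl)oxy]benzoate (not isolated) | COc1cc(C)c(C(=O)Oc2cc(C)c(C(=O)OCC[Si](C)(C)C)c(O[Si](C)(C)C)c2C)c(OC)c1CO[Si](C)(C)C(C)(C)C | intermediate
22 | 2-(trimethylsilyl)ethyl 4-{[3-({[tert-butyl(dimethyl)silyl]oxy}methyl)-2,4-dimethoxy-6-methylbenzoyl]oxy}-2-hydroxy-3,6-dimethylbenzoate | COc1cc(C)c(C(=O)Oc2cc(C)c(C(=O)OCC[Si](C)(C)C)c(O)c2C)c(OC)c1CO[Si](C)(C)C(C)(C)C | intermediate
23 | 2-hydroxy-4-{[3-(hydroxymethyl)-2,4-dimethoxy-6-methylbenzoyl]oxy}-3,6-dimethylbenzoic acid (achiral) | COc1cc(C)c(C(=O)Oc2cc(C)c(C(=O)O)c(O)c2C)c(OC)c1CO | target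

**Step count and risks**
Total steps: 7. Longest linear sequence: 4 steps (steps 2, 3, 6 and 7, from 4 to 23; the lines through step 1 and through steps 4 and 5 are equally long).

The three steps most likely to fail:

Step 6 (key step). The crowded diene and the β-methyl ynoate may combine too slowly, so that the ketene acetal decomposes or polymerises before it cycloadds, or regiocontrol may erode at the temperature that is needed. The fallback gives up the ring construction and makes the C1–carbonyl bond by carbonylation; it sets out from 15 and comes back to the route at 22. 1,3-Dimethoxy-5-methylbenzene F1 would be lithiated between the two methoxy groups (nBuLi, TMEDA, THF, 0 °C) and formylated with DMF to 2,6-dimethoxy-4-methylbenzaldehyde F2. Reduction (NaBH4, MeOH) would give (2,6-dimethoxy-4-methylphenyl)methanol F3, and silylation (TBSCl, imidazole, DMF) tert-butyl[(2,6-dimethoxy-4-methylphenyl)methoxy]dimethylsilane F4. Iodination (N-iodosuccinimide, MeCN; the two free ring positions are equivalent) would give tert-butyl[(3-iodo-2,6-dimethoxy-4-methylphenyl)methoxy]dimethylsilane F5. Aryloxycarbonylation of F5 with the free 4-OH of 15 (Pd(OAc)2, Xantphos, CO 1 atm, Et3N, toluene, 80 °C) should then give 22.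

Step 3. The lithiated phosphine oxide may add in a conjugate sense to the methoxy enone, or may enolise the α-silyloxy ketone, so that no 1,2-adduct forms. The fallback moves the olefination to an aldehyde and builds the diene by acylation; it sets out from 3 and comes back to the route at 22. {[tert-Butyl(dimethyl)silyl]oxy}acetaldehyde F6 would take the same Horner–Wittig sequence with 3 to give the ketene acetal tert-butyl[(3,3-dimethoxyprop-2-en-1-yl)oxy]dimethylsilane F7. C-Acylation of F7 (AcCl, Et3N, Et2O, 0 °C) would give 3-({[tert-butyl(dimethyl)silyl]oxy}methyl)-4,4-dimethoxybut-3-en-2-one F8, and enol silylation (Me3SiOTf, Et3N, Et2O, 0 °C) the diene 2-({[tert-butyl(dimethyl)silyl]oxy}methyl)-1,1-dimethoxy-3-[(trimethylsilyl)oxy]buta-1,3-diene F9. Cycloaddition of F9 with 18 under the conditions of step 6 should give, after loss of methanol and aqueous desilylation, 2-(trimethylsilyl)ethyl 4-{[3-({[tert-butyl(dimethyl)silyl]oxy}methyl)-4-hydroxy-2-methoxy-6-methylbenzoyl]oxy}-2-hydroxy-3,6-dimethylbenzoate F10. Its free, non-chelated 4-OH on ring A would be methylated (MeI 1.1 equiv, K2CO3, acetone, rt) in the presence of the hydrogen-bonded OH of ring B, to give 22.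

Step 7. The basic fluoride that the silylethyl ester needs may cleave or transesterify the depside link, and buffered fluoride may leave the ester untouched. The fallback uses an ester that is cleaved by reduction; it sets out from 12 and comes back to the route at 23. Mitsunobu esterification of 12 with 2,2,2-trichloroethanol F11 would give 2,2,2-trichloroethyl 2,4-dihydroxy-3,6-dimethylbenzoate F12. The conditions of step 5 would give 2,2,2-trichloroethyl 4-(but-2-ynoyloxy)-2-hydroxy-3,6-dimethylbenzoate F13, and those of step 6 with 11 would give 2,2,2-trichloroethyl 4-{[3-({[tert-butyl(dimethyl)silyl]oxy}methyl)-2,4-dimethoxy-6-methylbenzoyl]oxy}-2-hydroxy-3,6-dimethylbenzoate F14. Buffered fluoride (Bu4NF/AcOH 1:1, THF, 0 °C → rt) would then remove only the silyl ether, to give 2,2,2-trichloroethyl 2-hydroxy-4-{[3-(hydroxymethyl)-2,4-dimethoxy-6-methylbenzoyl]oxy}-3,6-dimethylbenzoate F15. Zinc dust (Zn, aq. NH4OAc/THF, rt) would fragment the trichloroethyl ester under neutral conditions to 23.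

## Further compounds
F1 | step 6 | 1,3-dimethoxy-5-methylbenzene | COc1cc(C)cc(OC)c1
F2 | step 6 | 2,6-dimethoxy-4-methylbenzaldehyde | COc1cc(C)cc(OC)c1C=O
F3 | step 6 | (2,6-dimethoxy-4-methylphenyl)methanol | COc1cc(C)cc(OC)c1CO
F4 | step 6 | tert-butyl[(2,6-dimethoxy-4-methylphenyl)methoxy]dimethylsilane | COc1cc(C)cc(OC)c1CO[Si](C)(C)C(C)(C)C
F5 | step 6 | tert-butyl[(3-iodo-2,6-dimethoxy-4-methylphenyl)methoxy]dimethylsilane | COc1cc(C)c(I)c(OC)c1CO[Si](C)(C)C(C)(C)C
F6 | step 3 | {[tert-butyl(dimethyl)silyl]oxy}acetaldehyde | O=CCO[Si](C)(C)C(C)(C)C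
F7 | step 3 | tert-butyl[(3,3-dimethoxyprop-2-en-1-yl)oxy]dimethylsilane | COC(OC)=CCO[Si](C)(C)C(C)(C)C
F8 | step 3 | 3-({[tert-butyl(dimethyl)silyl]oxy}methyl)-4,4-dimethoxybut-3-en-2-one | CC(=O)C(CO[Si](C)(C)C(C)(C)C)=C(OC)OC
F9 | step 3 | 2-({[tert-butyl(dimethyl)silyl]oxy}methyl)-1,1-dimethoxy-3-[(trimethylsilyl)oxy]buta-1,3-diene | C=C(O[Si](C)(C)C)C(CO[Si](C)(C)C(C)(C)C)=C(OC)OC
F10 | step 3 | 2-(trimethylsilyl)ethyl 4-{[3-({[tert-butyl(dimethyl)silyl]oxy}methyl)-4-hydroxy-2-methoxy-6-methylbenzoyl]oxy}-2-hydroxy-3,6-dimethylbenzoate | COc1c(CO[Si](C)(C)C(C)(C)C)c(O)cc(C)c1C(=O)Oc1cc(C)c(C(=O)OCC[Si](C)(C)C)c(O)c1C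
F11 | step 7 | 2,2,2-trichloroethanol | OCC(Cl)(Cl)Cl
F12 | step 7 | 2,2,2-trichloroethyl 2,4-dihydroxy-3,6-dimethylbenzoate | Cc1cc(O)c(C)c(O)c1C(=O)OCC(Cl)(Cl)Cl
F13 | step 7 | 2,2,2-trichloroethyl 4-(but-2-ynoyloxy)-2-hydroxy-3,6-dimethylbenzoate | CC#CC(=O)Oc1cc(C)c(C(=O)OCC(Cl)(Cl)Cl)c(O)c1C
F14 | step 7 | 2,2,2-trichloroethyl 4-{[3-({[tert-butyl(dimethyl)silyl]oxy}methyl)-2,4-dimethoxy-6-methylbenzoyl]oxy}-2-hydroxy-3,6-dimethylbenzoate | COc1cc(C)c(C(=O)Oc2cc(C)c(C(=O)OCC(Cl)(Cl)Cl)c(O)c2C)c(OC)c1CO[Si](C)(C)C(C)(C)C
F15 | step 7 | 2,2,2-trichloroethyl 2-hydroxy-4-{[3-(hydroxymethyl)-2,4-dimethoxy-6-methylbenzoyl]oxy}-3,6-dimethylbenzoate | COc1cc(C)c(C(=O)Oc2cc(C)c(C(=O)OCC(Cl)(Cl)Cl)c(O)c2C)c(OC)c1CO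
A1 | direct plan | methyl 2,4-dihydroxy-6-methylbenzoate | COC(=O)c1c(C)cc(O)cc1O
A2 | direct plan | 3-({[tert-butyl(dimethyl)silyl]oxy}methyl)-2,4-dimethoxy-6-methylbenzoic acid | Cc1cc(OC)c(CO[Si](C)(C)C(C)(C)C)c(OC)c1C(=O)O
A3 | direct plan | allyl 2,4-dihydroxy-3,6-dimethylbenzoate | C=CCOC(=O)c1c(C)cc(O)c(C)c1O
A4 | direct plan | allyl 4-{[3-({[tert-butyl(dimethyl)silyl]oxy}methyl)-2,4-dimethoxy-6-methylbenzoyl]oxy}-2-hydroxy-3,6-dimethylbenzoate | C=CCOC(=O)c1c(C)cc(OC(=O)c2c(C)cc(OC)c(CO[Si](C)(C)C(C)(C)C)c2OC)c(C)c1O
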